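## Analysis of the target

The target is a flavone: a 4H-chromen-4-one in which the benzo ring A (C4a to C8a) is fused to the pyranone ring C (O1, C2, C3, C4), and C2 carries the phenyl ring B. It has no stereocentre. The C2–C1' axis is not expected to be configurationally stable, because the chromone side flanks it only with O1 and C3–H. Ring A is fully substituted: C5 and C6 carry free hydroxyls, C7 and C8 carry methoxy groups, C8a carries the ring oxygen, and only C4a carries carbon. Ring B has a hydroxyl at C2' and a methoxy group at C6', both ortho to the bond to C2. The difficulty is oxygen bookkeeping and crowding. Three hydroxyls must end free beside three methyl ethers, and the 5,6-dihydroxy-7,8-dimethoxy pattern must not be confused with the 5,8-dihydroxy-6,7-dimethoxy isomer, which arises whenever an open-chain precursor can close through either ortho oxygen. In addition, C2 is bonded to a doubly ortho-substituted ring. The 5,6-catechol on an electron-rich ring is easily oxidised, and 5-hydroxyflavones can open and isomerise in hot strong acid or base, so the catechol should be released last and under mild, non-oxidising conditions. The strategy rests on one feature: in a ring A phenol that already carries all five oxygens, C4a is the only carbon bearing hydrogen and lies ortho to the oxygen that becomes O1, so an acyl carbon tethered through O1–C2=C3 can close ring C only at C4a.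

## Retrosynthetic reasoning

**Protecting groups (16 ⇐ 15 ⇐ 14).** The three oxygens that end as free hydroxyls are masked differently from the three methyl ethers. O5 and O6 are adjacent and are tied together as an isopropylidene ketal, so the oxidation-prone catechol is released only in the last step, from 15, by aqueous acid. O2' is carried as a benzyl ether in 14 and freed by hydrogenolysis. The benzyl group is needed because a free or acid-labile O2' could attack the activated carboxyl of the key step and give a coumarin.

**C4–C4a (14 ⇐ 13 ⇐ 12), the key disconnection.** Cutting the bond between the carbonyl carbon and ring A leads to the 3-aryloxy-3-arylacrylic acid 12, activated as its mixed anhydride 13. This cut is preferred over the others for three reasons: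
- Cutting O1–C2 or C3–C4 would require an acyl group to be placed on the pentaoxygenated ring by an intermolecular reaction first.
- Cutting C2–C1' would require a coupling to a doubly ortho-substituted aryl partner.
- Cutting C4–C4a makes the acylation intramolecular and its position certain, because O1 is already attached and C4a is the only free carbon.

The forward reaction must acylate a very electron-rich arene without harming the ketal or the benzyl ether.

**O1–C2 (12 ⇐ 11 ⇐ 5 + 10).** The enol ether bond is cut to the ring A phenol 5 and the arylpropynoate 10. The forward reaction is conjugate addition of the phenoxide to the ynoate, and anti addition gives the Z geometry (aryloxy cis to carboxyl) that the ring closure needs. Saponification of ester 11 then frees acid 12. This joins the two aromatic halves late and in two steps.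

**C3–C4 and C2≡C3 (10 ⇐ 9 ⇐ 8 ⇐ 7 ⇐ 6).** The ester carbon (C4) is cut from acetylide 9, and the alkyne is traced to dibromoalkene 8 and aldehyde 7. The aldehyde carbon of the commercial salicylaldehyde 6 becomes C2. Its two ortho oxygens are already differentiated as hydroxyl and methoxy, so ring B needs only O-benzylation.

**Ring A oxygens (5 ⇐ 4 ⇐ 3 ⇐ 2 ⇐ 1).** The ketal is cut to triol 4, which comes from triacetate 3 and quinone 2. Phenol 1 supplies the two methoxy groups (C7 and C8). Oxidation to the para-quinone provides the oxygen pair that becomes O1 and O6. Acetoxylation of the quinone adds O5. Because 2 is symmetric, only one triacetate can form. In 4 only one pair of hydroxyls is adjacent, so ketalisation leaves free exactly the hydroxyl that becomes O1.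

## Alternatives that were turned down

**Alternative 1:** squarate ring expansion to build ring A.
- Disconnection: the C5–C6 bond of ring A. The ring is assembled from a four-carbon squaric unit (C6, C7, C8, C8a, with both methoxy groups) and the C=C bond of a dioxinone (C4a and C5, with C4 as its carbonyl and O5 as its ring oxygen).
- Forward key step: heating the racemic 4-(2,2-dimethyl-4-oxo-4H-1,3-dioxin-5-yl)-4-hydroxy-2,3-dimethoxycyclobut-2-en-1-one A2 opens the four-membered ring to its ketene form. The ketene carbon (C6) closes onto the dioxinone CH (C5) in a 6π electrocyclisation, and tautomerisation gives 5,8-dihydroxy-6,7-dimethoxy-2,2-dimethyl-4H-1,3-benzodioxin-4-one A1.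
- For it: every oxygen of ring A is placed by bond construction under neutral thermal conditions, and no arene has to act as a nucleophile. On certainty of the ring A pattern it is at least as strong as the chosen route.
- Against it: A1 is only ring A plus C4, so C3, C2 and ring B must still be attached at the lactone carbonyl. Once the dioxinone is opened, the acyl group is flanked by two free ortho hydroxyls, so pyranone closure can go either way and would give the 5,8-dihydroxy-6,7-dimethoxy flavone unless extra protecting steps distinguish them. A1 is a para-hydroquinone and oxidation-prone. The vinyl anion needed to make A2 is β-oxygenated, carries an ester, and is liable to fragment.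
- Comparison: in the chosen route O1 is bonded to C2 before ring C closes and C4a is the only free site, so the isomer question cannot arise. Both aromatic rings are bought, so the skeleton is reached in fewer steps.

**Alternative 2:** Danheiser benzannulation to build ring B on the chromone.
- Disconnection: ring B itself, at C1'–C2' and C5'–C6'.
- Forward key step: cyclobut-2-en-1-one A5 opens thermally to its ketene form, which adds (2+2) across the alkynyl ether of 2-(methoxyethynyl)-7,8-dimethoxychromone 5,6-acetonide A4, the ketene carbon bonding to the alkyne carbon on C2. A 4π opening and 6π closure then re-form C2'–C3' and give, after tautomerisation, 2-(2-hydroxy-6-methoxyphenyl)-7,8-dimethoxychromone 5,6-acetonide A3, which is the same compound as 15.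
- For it: the mechanism itself sets the 2'-hydroxyl/6'-methoxy distinction, ring B needs no protecting group, and the crowded C2–C1' bond is never made by coupling. On these points it is stronger than the chosen route, which spends a benzyl group and a hydrogenolysis on O2'.
- Against it: the whole chromone with its pentaoxygenated ring A must already exist in A4, so the real problem of this target is only moved upstream. Converting a C2 substituent into a methoxyethynyl group costs further steps. The alkynyl ether of A4 is conjugated with the chromone carbonyl, which lowers the nucleophilicity the ketene addition depends on. The chromone C2=C3 bond and the volatile, polymerisable A5 invite side reactions.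
- Comparison: the chosen route takes ring B from a commercial salicylaldehyde whose ortho oxygens are already distinguished, and spends its steps on ring A and its union with ring C.

**Alternative 3:** polyketide-type Claisen folding of ring A onto a pyranone.
- Disconnection: the C4a–C5 bond. Ring A is folded from an acyclic chain on a preformed 2-aryl-4-pyranone.
- Forward key step: base removes the C8 proton of methyl 2-(benzyloxy)-4-{6-[2-(benzyloxy)-6-methoxyphenyl]-4-oxo-4H-pyran-2-yl}-4-methoxy-3-oxobutanoate A7 (mixture of stereoisomers). The dienolate attacks the ester carbon (C5) through C4a, methoxide leaves, and two enolisations aromatise ring A to 6-(benzyloxy)-2-(2-benzyloxy-6-methoxyphenyl)-5,7-dihydroxy-8-methoxychromen-4-one A6.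
- For it: ring B and the pyranone are in place, the key step is basic, and no oxidation-sensitive polyphenol is handled early. In A6 the chelated 5-hydroxyl can be told from the 7-hydroxyl, so selective 7-O-methylation and one hydrogenolysis would finish. That end game is as short as the one from 14.
- Against it: A7 is a densely oxygenated β-keto ester that must be built by several acylations, each with O- versus C-acylation problems, and it carries two stereocentres of no use. Its most acidic proton is at C6, between ketone and ester; the enolate formed there deactivates the very ester carbon that must be attacked, so closure has to proceed from a dianion. The dienolate can also react through C8, and the pyranone can open in base.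
- Comparison: the chosen route never has to build a carbon–carbon bond within ring A. All six carbons and five oxygens of ring A come from one dimethoxyphenol by two oxidations, and the single bond from ring A to C4 is made where only one site is free.

Key step: step 9

Remark on the chemistry (assumption): the phenoxide is taken to add anti across the alkyne in step 7, so 11, 12 and 13 are drawn with Z geometry. Partial loss of this geometry is expected to be tolerated in step 9, because the C2=C3 bond can isomerise through its C3-protonated form.

## Route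

Step 1
Reactants: 1 2,3-dimethoxyphenol
Product: 2 2,3-dimethoxy-1,4-benzoquinone
Conditions: (KSO3)2NO (2.5 equiv), KH2PO4, H2O/acetone, 0 °C to rt
Reagents that add atoms: potassium nitrosodisulfonate, [K+].[K+].[O]N(S(=O)(=O)[O-])S(=O)(=O)[O-]
Why: Teuber oxidation: the nitrosodisulfonate radical oxidises a phenol with a free para position (C4 of 1) to the para-quinone, and the two methoxy groups are untouched.

Step 2
Reactants: 2 2,3-dimethoxy-1,4-benzoquinone
Product: 3 5,6-dimethoxybenzene-1,2,4-triyl triacetate
Conditions: Ac2O, H2SO4 (cat.), 25–40 °C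
Reagents that add atoms: acetic anhydride, CC(=O)OC(C)=O
Why: Thiele–Winter acetoxylation: acid-catalysed conjugate addition of acetate to the quinone, enolisation and acetylation; the two free quinone carbons of 2 are equivalent by symmetry, so a single triacetate should form.

Step 3
Reactants: 3 5,6-dimethoxybenzene-1,2,4-triyl triacetate
Product: 5 6,7-dimethoxy-2,2-dimethyl-1,3-benzodioxol-5-ol, via 5,6-dimethoxybenzene-1,2,4-triol 4 (not isolated)
Conditions: HCl, MeOH, Ar, 50 °C; evaporate; then Me2C(OMe)2, TsOH·H2O (cat.), toluene, reflux, 4 Å MS (MeOH removal)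
Reagents that add atoms: 2,2-dimethoxypropane, COC(C)(C)OC
Why: Acid-catalysed methanolysis removes the three acetyl groups without exposing the oxidation-prone triol to base, and ketal exchange then closes the five-membered dioxole on the only pair of adjacent hydroxyls; the third hydroxyl has no hydroxyl neighbour and stays free.

Step 4
Reactants: 6 2-hydroxy-6-methoxybenzaldehyde
Product: 7 2-(benzyloxy)-6-methoxybenzaldehyde
Conditions: BnBr, K2CO3, DMF, 50 °C
Reagents that add atoms: benzyl bromide, BrCc1ccccc1
Why: Williamson ether synthesis on the phenoxide; benzyl is chosen because it survives organolithium, base and acylating conditions and is removed by hydrogenolysis.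

Step 5
Reactants: 7 2-(benzyloxy)-6-methoxybenzaldehyde
Product: 8 1-(benzyloxy)-2-(2,2-dibromoethenyl)-3-methoxybenzene
Conditions: CBr4, PPh3, CH2Cl2, 0 °C
Reagents that add atoms: carbon tetrabromide, BrC(Br)(Br)Br
Why: Corey–Fuchs olefination (Wittig-type reaction of the dibromomethylene ylide) turns the aldehyde carbon, the future C2, into a dibromoalkene; aromatic aldehydes with two ortho alkoxy groups are suitable substrates.

Step 6
Reactants: 8 1-(benzyloxy)-2-(2,2-dibromoethenyl)-3-methoxybenzene
Product: 10 methyl 3-[2-(benzyloxy)-6-methoxyphenyl]prop-2-ynoate, via lithium [2-(benzyloxy)-6-methoxyphenyl]acetylide 9 (not isolated)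
Conditions: n-BuLi (2.1 equiv), THF, −78 °C; then ClCO2Me, −78 °C to rt
Reagents that add atoms: methyl chloroformate, COC(=O)Cl
Why: Second stage of the Corey–Fuchs sequence: bromine–lithium exchange and Fritsch–Buttenberg–Wiechell rearrangement give the alkyne, which the second equivalent of n-BuLi deprotonates; acylation of the acetylide by the chloroformate brings in C4 as the ester.

Step 7
Reactants: 5 6,7-dimethoxy-2,2-dimethyl-1,3-benzodioxol-5-ol; 10 methyl 3-[2-(benzyloxy)-6-methoxyphenyl]prop-2-ynoate
Product: 11 methyl (2Z)-3-[2-(benzyloxy)-6-methoxyphenyl]-3-[(6,7-dimethoxy-2,2-dimethyl-1,3-benzodioxol-5-yl)oxy]prop-2-enoate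
Conditions: Cs2CO3 (0.2 equiv), DMF (degassed), Ar, 60 °C
Reagents that add atoms: none
Why: Base-catalysed oxa-Michael addition of the phenoxide of 5 to the ynoate forms O1–C2 at the β-carbon; anti protonation of the vinyl anion places the aryloxy group cis to the ester (Z), the geometry needed for ring closure.

Step 8
Reactants: 11 methyl (2Z)-3-[2-(benzyloxy)-6-methoxyphenyl]-3-[(6,7-dimethoxy-2,2-dimethyl-1,3-benzodioxol-5-yl)oxy]prop-2-enoate
Product: 12 (2Z)-3-[2-(benzyloxy)-6-methoxyphenyl]-3-[(6,7-dimethoxy-2,2-dimethyl-1,3-benzodioxol-5-yl)oxy]prop-2-enoic acid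
Conditions: LiOH·H2O, THF/MeOH/H2O, rt; then 1 M HCl to pH 3, 0 °C
Reagents that add atoms: lithium hydroxide, [Li+].[OH-]
Why: Saponification (acyl–oxygen cleavage by hydroxide) of the methyl ester; the ketal, the benzyl ether and the enol ether are stable to base, and brief cold acidification spares the ketal.

Step 9
Reactants: 12 (2Z)-3-[2-(benzyloxy)-6-methoxyphenyl]-3-[(6,7-dimethoxy-2,2-dimethyl-1,3-benzodioxol-5-yl)oxy]prop-2-enoic acid
Product: 14 2-[2-(benzyloxy)-6-methoxyphenyl]-7,8-dimethoxychromone 5,6-acetonide, via mixed trifluoroacetic anhydride 13 (not isolated)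
Conditions: (CF3CO)2O (3 equiv), CH2Cl2 (0.02 M), 0 °C to rt
Reagents that add atoms: none
Why: Trifluoroacetic anhydride converts the carboxylic acid into the mixed anhydride 13; its acyl carbon (C4), or the acylium ion formed by loss of trifluoroacetate, is attacked by C4a of ring A, and loss of the C4a proton restores aromaticity and gives the 4-pyranone. The closest known reaction types are the classical acid-mediated ring closure of 3-aryloxy-3-arylacrylic acids to flavones and the intramolecular Friedel–Crafts acylation of activated arenes through mixed trifluoroacetic anhydrides. Ring C closes in a 6-exo-trig fashion at the acyl carbon, with the C4a–C8a bond of the arene inside the new ring. No stereocentre is formed. The step needs site selectivity for C4a: it is the only ring A carbon that bears hydrogen, it is ortho to O1 and to the ketal oxygen on C5 and para to the C7 methoxy group, and the Z geometry holds the acyl group next to it. Ring B cannot compete by indenone formation because both of its ortho carbons carry oxygen, and O2' stays benzylated so that it cannot lactonise to a coumarin. If the alkene geometry is partly lost, reversible protonation at C3 gives a cation stabilised by O1 and ring B, through which the reactive geometry can be regained. The absence of a strong Brønsted or Lewis acid should leave the benzyl ether, the ketal and the methyl ethers intact.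

Step 10
Reactants: 14 2-[2-(benzyloxy)-6-methoxyphenyl]-7,8-dimethoxychromone 5,6-acetonide
Product: 15 2-(2-hydroxy-6-methoxyphenyl)-7,8-dimethoxychromone 5,6-acetonide
Conditions: H2 (1 atm), 10% Pd/C, EtOAc/MeOH, rt
Reagents that add atoms: none
Why: Catalytic hydrogenolysis of the benzyl aryl ether; the conjugated C2=C3 bond of the chromone, the ketal and the methyl ethers are not expected to react at 1 atm.

Step 11
Reactants: 15 2-(2-hydroxy-6-methoxyphenyl)-7,8-dimethoxychromone 5,6-acetonide
Product: 16 5,6,2'-trihydroxy-7,8,6'-trimethoxyflavone
Conditions: CF3CO2H/H2O (9:1), Ar, rt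
Reagents that add atoms: none
Why: Acid-catalysed hydrolysis of the ketal through the aryloxy-stabilised oxocarbenium ion; O5 is a good leaving group because it is conjugated with the C4 carbonyl, the methyl ethers are stable, and the catechol appears only in this last, non-oxidising step.

## Compound list

1 | 2,3-dimethoxyphenol | COc1cccc(O)c1OC | starting material
2 | 2,3-dimethoxy-1,4-benzoquinone | COC1=C(OC)C(=O)C=CC1=O | intermediate
3 | 5,6-dimethoxybenzene-1,2,4-triyl triacetate | CC(=O)Oc1cc(OC(C)=O)c(OC)c(OC)c1OC(C)=O | intermediate
4 | 5,6-dimethoxybenzene-1,2,4-triol | Oc1cc(O)c(OC)c(OC)c1O | intermediate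
5 | 6,7-dimethoxy-2,2-dimethyl-1,3-benzodioxol-5-ol | CC1(C)Oc2cc(O)c(OC)c(OC)c2O1 | intermediate
6 | 2-hydroxy-6-methoxybenzaldehyde | COc1cccc(O)c1C=O | starting material
7 | 2-(benzyloxy)-6-methoxybenzaldehyde | COc1cccc(OCc2ccccc2)c1C=O | intermediate
8 | 1-(benzyloxy)-2-(2,2-dibromoethenyl)-3-methoxybenzene | COc1cccc(OCc2ccccc2)c1C=C(Br)Br | intermediate
9 | lithium [2-(benzyloxy)-6-methoxyphenyl]acetylide | COc1cccc(OCc2ccccc2)c1C#C[Li] | intermediate
10 | methyl 3-[2-(benzyloxy)-6-methoxyphenyl]prop-2-ynoate | COC(=O)C#Cc1c(OC)cccc1OCc1ccccc1 | intermediate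
11 | methyl (2Z)-3-[2-(benzyloxy)-6-methoxyphenyl]-3-[(6,7-dimethoxy-2,2-dimethyl-1,3-benzodioxol-5-yl)oxy]prop-2-enoate | COC(=O)/C=C(\Oc1cc2OC(C)(C)Oc2c(OC)c1OC)c1c(OC)cccc1OCc1ccccc1 | intermediate
12 | (2Z)-3-[2-(benzyloxy)-6-methoxyphenyl]-3-[(6,7-dimethoxy-2,2-dimethyl-1,3-benzodioxol-5-yl)oxy]prop-2-enoic acid | OC(=O)/C=C(\Oc1cc2OC(C)(C)Oc2c(OC)c1OC)c1c(OC)cccc1OCc1ccccc1 | intermediate
13 | (2Z)-3-[2-(benzyloxy)-6-methoxyphenyl]-3-[(6,7-dimethoxy-2,2-dimethyl-1,3-benzodioxol-5-yl)oxy]prop-2-enoic trifluoroacetic anhydride | O=C(OC(=O)C(F)(F)F)/C=C(\Oc1cc2OC(C)(C)Oc2c(OC)c1OC)c1c(OC)cccc1OCc1ccccc1 | intermediate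
14 | 2-[2-(benzyloxy)-6-methoxyphenyl]-7,8-dimethoxychromone 5,6-acetonide | COc1cccc(OCc2ccccc2)c1-c1cc(=O)c2c3OC(C)(C)Oc3c(OC)c(OC)c2o1 | intermediate
15 | 2-(2-hydroxy-6-methoxyphenyl)-7,8-dimethoxychromone 5,6-acetonide | COc1cccc(O)c1-c1cc(=O)c2c3OC(C)(C)Oc3c(OC)c(OC)c2o1 | intermediate
16 | 5,6,2'-trihydroxy-7,8,6'-trimethoxyflavone | COc1cccc(O)c1-c1cc(=O)c2c(O)c(O)c(OC)c(OC)c2o1 | target

## Step count and least certain steps

Total step count: 11. Longest linear sequence: 8 steps (steps 1, 2, 3, 7, 8, 9, 10, 11; the ring B branch through steps 4, 5, 6 is equally long).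

**Step 9 (key step).** The acyl carbon of 13 is part of a vinylogous carbonate and may be too weak an electrophile, so the cyclisation may stall. Prolonged contact with the trifluoroacetic acid formed could then bring debenzylative lactonisation through O2' (if the carboxyl comes to lie cis to ring B), trifluoroacetylation of ring B at C3' or C5', or opening of the ketal. Fallback, from 5 and acetylide 9 to 14: form the C4–C4a bond first and the O1–C2 bond last. Phenol 5 is ortho-formylated at its only free ring carbon (MgCl2, Et3N, paraformaldehyde, MeCN, reflux) to give 5-hydroxy-6,7-dimethoxy-2,2-dimethyl-1,3-benzodioxole-4-carbaldehyde F1. Its sodium phenoxide (NaH, THF) is treated with acetylide 9, made from 8 as in step 6, to give racemic 4-{3-[2-(benzyloxy)-6-methoxyphenyl]-1-hydroxyprop-2-yn-1-yl}-6,7-dimethoxy-2,2-dimethyl-1,3-benzodioxol-5-ol F2. MnO2 in CH2Cl2 should oxidise the propargylic alcohol to 3-[2-(benzyloxy)-6-methoxyphenyl]-1-(5-hydroxy-6,7-dimethoxy-2,2-dimethyl-1,3-benzodioxol-4-yl)prop-2-yn-1-one F3. Et2NH in EtOH should then close ring C by 6-endo-dig oxa-Michael addition through the enaminone, giving 14.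

**Step 7.** The conjugate addition may be slow: the β-carbon of 10 is shielded by the two ortho substituents of ring B, and their electron donation lowers its electrophilicity. At the higher temperatures then needed, carbon alkylation through C4a and oxidation of the electron-rich phenoxide can take over. Fallback, from 10 to 11: make the O1–C2 bond by a copper-mediated coupling instead of a conjugate addition. Anti hydroiodination of 10 (NaI, AcOH, 70 °C) should give methyl (2Z)-3-[2-(benzyloxy)-6-methoxyphenyl]-3-iodoprop-2-enoate F4. Ullmann-type coupling of F4 with phenol 5 (CuI, N,N-dimethylglycine, K3PO4, dioxane, 90 °C) should proceed with retention at the vinyl carbon and give 11.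

**Step 3.** Ketal exchange on a catechol is an unfavourable equilibrium, so the ketalisation may stay incomplete, and the long heating it then needs exposes triol 4 to oxidation. Fallback, from 4 to 16: use an irreversible ketalisation and a ketal that is removed together with the benzyl ether.
- Triol 4, made from 3 as in step 3, is heated with dichlorodiphenylmethane (diphenyl ether, 170 °C, N2 stream) to give 6,7-dimethoxy-2,2-diphenyl-1,3-benzodioxol-5-ol F5.
- F5 replaces 5 in step 7 and should give methyl (2Z)-3-[2-(benzyloxy)-6-methoxyphenyl]-3-[(6,7-dimethoxy-2,2-diphenyl-1,3-benzodioxol-5-yl)oxy]prop-2-enoate F6.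
- Saponification as in step 8 should give (2Z)-3-[2-(benzyloxy)-6-methoxyphenyl]-3-[(6,7-dimethoxy-2,2-diphenyl-1,3-benzodioxol-5-yl)oxy]prop-2-enoic acid F7.
- Under the conditions of step 9 this should pass through (2Z)-3-[2-(benzyloxy)-6-methoxyphenyl]-3-[(6,7-dimethoxy-2,2-diphenyl-1,3-benzodioxol-5-yl)oxy]prop-2-enoic trifluoroacetic anhydride F8 and cyclise to 2-[2-(benzyloxy)-6-methoxyphenyl]-7,8-dimethoxychromone 5,6-(diphenylmethylene) ketal F9.
- One hydrogenolysis (H2, Pd(OH)2/C, THF/MeOH) should remove the benzyl ether and the diphenylmethylene ketal together and give 16, so steps 10 and 11 merge into one.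

**Step 8.** Hydroxide may add to C2, the β-carbon of the vinylogous carbonate, and expel the aryloxide of 5, or the 3-aryloxyacrylic acid may lose carbon dioxide on acidification. Fallback, from acetylide 9 to 12: avoid hydroxide by using an ester that is cleaved under neutral conditions. Acetylide 9 is trapped with allyl chloroformate instead of methyl chloroformate to give prop-2-en-1-yl 3-[2-(benzyloxy)-6-methoxyphenyl]prop-2-ynoate F10. Addition of 5 as in step 7 should give prop-2-en-1-yl (2Z)-3-[2-(benzyloxy)-6-methoxyphenyl]-3-[(6,7-dimethoxy-2,2-dimethyl-1,3-benzodioxol-5-yl)oxy]prop-2-enoate F11. Pd(PPh3)4 (cat.) with morpholine in THF at rt should transfer the allyl group to the amine and release 12.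

## Further compounds

F1 | step 9 | 5-hydroxy-6,7-dimethoxy-2,2-dimethyl-1,3-benzodioxole-4-carbaldehyde | O=Cc1c(O)c(OC)c(OC)c2OC(C)(C)Oc12
F2 | step 9 | 4-{3-[2-(benzyloxy)-6-methoxyphenyl]-1-hydroxyprop-2-yn-1-yl}-6,7-dimethoxy-2,2-dimethyl-1,3-benzodioxol-5-ol (racemic) | OC(C#Cc1c(OC)cccc1OCc1ccccc1)c1c(O)c(OC)c(OC)c2OC(C)(C)Oc12
F3 | step 9 | 3-[2-(benzyloxy)-6-methoxyphenyl]-1-(5-hydroxy-6,7-dimethoxy-2,2-dimethyl-1,3-benzodioxol-4-yl)prop-2-yn-1-one | O=C(C#Cc1c(OC)cccc1OCc1ccccc1)c1c(O)c(OC)c(OC)c2OC(C)(C)Oc12
F4 | step 7 | methyl (2Z)-3-[2-(benzyloxy)-6-methoxyphenyl]-3-iodoprop-2-enoate | COC(=O)/C=C(\I)c1c(OC)cccc1OCc1ccccc1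
F5 | step 3 | 6,7-dimethoxy-2,2-diphenyl-1,3-benzodioxol-5-ol | Oc1cc2OC(c3ccccc3)(c3ccccc3)Oc2c(OC)c1OC
F6 | step 3 | methyl (2Z)-3-[2-(benzyloxy)-6-methoxyphenyl]-3-[(6,7-dimethoxy-2,2-diphenyl-1,3-benzodioxol-5-yl)oxy]prop-2-enoate | COC(=O)/C=C(\Oc1cc2OC(c3ccccc3)(c3ccccc3)Oc2c(OC)c1OC)c1c(OC)cccc1OCc1ccccc1
F7 | step 3 | (2Z)-3-[2-(benzyloxy)-6-methoxyphenyl]-3-[(6,7-dimethoxy-2,2-diphenyl-1,3-benzodioxol-5-yl)oxy]prop-2-enoic acid | OC(=O)/C=C(\Oc1cc2OC(c3ccccc3)(c3ccccc3)Oc2c(OC)c1OC)c1c(OC)cccc1OCc1ccccc1
F8 | step 3 | (2Z)-3-[2-(benzyloxy)-6-methoxyphenyl]-3-[(6,7-dimethoxy-2,2-diphenyl-1,3-benzodioxol-5-yl)oxy]prop-2-enoic trifluoroacetic anhydride | O=C(OC(=O)C(F)(F)F)/C=C(\Oc1cc2OC(c3ccccc3)(c3ccccc3)Oc2c(OC)c1OC)c1c(OC)cccc1OCc1ccccc1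
F9 | step 3 | 2-[2-(benzyloxy)-6-methoxyphenyl]-7,8-dimethoxychromone 5,6-(diphenylmethylene) ketal | COc1cccc(OCc2ccccc2)c1-c1cc(=O)c2c3OC(c4ccccc4)(c4ccccc4)Oc3c(OC)c(OC)c2o1
F10 | step 8 | prop-2-en-1-yl 3-[2-(benzyloxy)-6-methoxyphenyl]prop-2-ynoate | C=CCOC(=O)C#Cc1c(OC)cccc1OCc1ccccc1
F11 | step 8 | prop-2-en-1-yl (2Z)-3-[2-(benzyloxy)-6-methoxyphenyl]-3-[(6,7-dimethoxy-2,2-dimethyl-1,3-benzodioxol-5-yl)oxy]prop-2-enoate | C=CCOC(=O)/C=C(\Oc1cc2OC(C)(C)Oc2c(OC)c1OC)c1c(OC)cccc1OCc1ccccc1
A1 | alternative 1 | 5,8-dihydroxy-6,7-dimethoxy-2,2-dimethyl-4H-1,3-benzodioxin-4-one | CC1(C)OC(=O)c2c(O)c(OC)c(OC)c(O)c2O1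
A2 | alternative 1 | 4-(2,2-dimethyl-4-oxo-4H-1,3-dioxin-5-yl)-4-hydroxy-2,3-dimethoxycyclobut-2-en-1-one (racemic) | COC1=C(OC)C(O)(C2=COC(C)(C)OC2=O)C1=O
A3 | alternative 2 | 2-(2-hydroxy-6-methoxyphenyl)-7,8-dimethoxychromone 5,6-acetonide | COc1cccc(O)c1-c1cc(=O)c2c3OC(C)(C)Oc3c(OC)c(OC)c2o1
A4 | alternative 2 | 2-(methoxyethynyl)-7,8-dimethoxychromone 5,6-acetonide | COC#Cc1cc(=O)c2c3OC(C)(C)Oc3c(OC)c(OC)c2o1
A5 | alternative 2 | cyclobut-2-en-1-one | O=C1C=CC1
A6 | alternative 3 | 6-(benzyloxy)-2-(2-benzyloxy-6-methoxyphenyl)-5,7-dihydroxy-8-methoxychromen-4-one | COc1cccc(OCc2ccccc2)c1-c1cc(=O)c2c(O)c(OCc3ccccc3)c(O)c(OC)c2o1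
A7 | alternative 3 | methyl 2-(benzyloxy)-4-{6-[2-(benzyloxy)-6-methoxyphenyl]-4-oxo-4H-pyran-2-yl}-4-methoxy-3-oxobutanoate (mixture of stereoisomers) | COC(=O)C(OCc1ccccc1)C(=O)C(OC)c1cc(=O)cc(o1)-c1c(OC)cccc1OCc1ccccc1
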